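The δ-lactone is cut at its CH2–CH2 bond (C15–C16) and at the bond from the lactone O–CH (C20) to the all-carbon quaternary centre C14. Both bonds form in one radical–polar crossover: •CH2CO2Et adds to the terminal CH2 of a 1,3-diene (exocyclic methylene on the seven-membered ring, conjugated with the cyclopentene C12=C13), Cr(II) intercepts the allyl radical, and the allylchromium attacks, through C14, the aldehyde C20 held 1,3-diaxially on the piperidine. This closes the cyclopentane of the 2-azabicyclo[3.2.1]octane and sets C14; lactonisation follows. The precursor is a tetracyclic dienyl keto-aldehyde made by two catalytic asymmetric conjugate additions and a lactone-directed malonate desymmetrisation.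

Key step: step 15

Atom labels used below: C1H3–C2H–C3H2–N4 with C26(=O) and C21 form the pyrrolidinone; N4–C5H2–C6H–C23–C22H2–C21 is the piperidine; C6–C7H2–C8H2–C9H–C13–C14–C23 is the seven-membered ring; C9–C10H2–C11H2–C12H=C13 is the cyclopentene; C14–C15H2–C16H2–C17(=O)–O19–C20H is the lactone; C23 bears C24H2–O25H.

Assumption: C2 is α to the C26 ketone and epimerisable, and its natural configuration (methyl trans to C20 across the pyrrolidinone) is taken as the more stable one; compounds 13–29 are carried as C2 epimer mixtures and converge in step 16.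

Step 1
Reactants: 1 cycloheptanone
Product: 2 cyclohepta-2,6-dien-1-one
Conditions: IBX (2.5 equiv), DMSO/fluorobenzene, 70 °C
Reagents that add atoms: none
Why: IBX dehydrogenation of the ketone on both α,β-positions with controlled stoichiometry should give the symmetric cross-conjugated dienone; no stereocentre is formed.

Step 2
Reactants: 2 cyclohepta-2,6-dien-1-one; 3 potassium vinyltrifluoroborate
Product: 4 (S)-6-ethenylcyclohept-2-en-1-one
Conditions: 3 (0.8 equiv), [Rh(cod)2]BF4 (3 mol %), (S)-BINAP, toluene/H2O, 100 °C
Reagents that add atoms: potassium vinyltrifluoroborate, C=C[B-](F)(F)F.[K+]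
Why: Rhodium-catalysed asymmetric 1,4-addition (Hayashi–Miyaura reaction) to one enone arm of the dienone; the BINAP enantiomer (chosen to give the drawn S centre, the future C6) controls the face, and the borate as limiting reagent restrains a second addition.

Step 3
Reactants: 4 (S)-6-ethenylcyclohept-2-en-1-one; 5 [2-(1,3-dioxan-2-yl)ethyl]magnesium bromide
Product: 6 (3S,6S)-3-[2-(1,3-dioxan-2-yl)ethyl]-6-ethenylcycloheptan-1-one
Conditions: CuBr·SMe2 (5 mol %), Josiphos, t-BuOMe, −75 °C; aq NH4Cl
Reagents that add atoms: [2-(1,3-dioxan-2-yl)ethyl]magnesium bromide, Br[Mg]CCC1OCCCO1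
Why: Copper-catalysed asymmetric conjugate addition of a Grignard reagent to the remaining enone; the ligand (enantiomer chosen to give the drawn centre, the future C9) sets the remote stereocentre independently of C6, so the minor enantiomer of 4 ends up as a separable diastereomer.

Step 4
Reactants: 6 (3S,6S)-3-[2-(1,3-dioxan-2-yl)ethyl]-6-ethenylcycloheptan-1-one
Product: 8 (6S,8aS)-6-ethenyl-1,2,6,7,8,8a-hexahydroazulen-4(5H)-one, via keto aldehyde 7 (not isolated)
Conditions: 2 M HCl, THF, 50 °C
Reagents that add atoms: none
Why: Acetal hydrolysis followed by intramolecular aldol condensation from the ketone α-carbon next to the side chain (acetal-Grignard cyclopentene annulation) should give the cyclopentene-fused enone C14(=O)–C13=C12; C9 is not enolisable (cross-conjugated position) and is retained.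

Step 5
Reactants: 9 3-amino-2-methylpropanoic acid (racemic); 10 allyl alcohol
Product: 11 allyl 3-amino-2-methylpropanoate (racemic, free base, used at once)
Conditions: SOCl2, allyl alcohol (solvent), 0 → 50 °C; then aq K2CO3, CH2Cl2
Reagents that add atoms: allyl alcohol, C=CCO
Why: Acid-mediated (Fischer-type) esterification of the amino acid; the stereocentre (future C2) is left racemic because it is reset in steps 11–16.

Step 6
Reactants: 8 (6S,8aS)-6-ethenyl-1,2,6,7,8,8a-hexahydroazulen-4(5H)-one; 11 allyl 3-amino-2-methylpropanoate
Product: 13 secondary amine, allyl 2-methyl-3-{[(4-oxo-1,2,4,5,6,7,8,8a-octahydroazulen-6-yl)methyl]amino}propanoate, via C5 aldehyde 12 (not isolated)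
Conditions: O3, CH2Cl2/MeOH, Sudan III, −78 °C; Me2S; then 11, AcOH (cat.), NaBH(OAc)3, ClCH2CH2Cl, 0 °C → rt
Reagents that add atoms: allyl 3-amino-2-methylpropanoate, CC(CN)C(=O)OCC=C
Why: Ozonolysis should cleave the electron-rich vinyl group well before the conjugated trisubstituted enone C=C, and the labile γ-keto aldehyde is trapped at once by reductive amination with a primary amine (imine, not enamine, so C6 is not epimerised), NaBH(OAc)3 leaving the ketone untouched.

Step 7
Reactants: 13 secondary amine; 14 diethyl bromomalonate
Product: 15 tertiary aminomalonate, diethyl 2-{[3-(allyloxy)-2-methyl-3-oxopropyl][(4-oxo-1,2,4,5,6,7,8,8a-octahydroazulen-6-yl)methyl]amino}malonate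
Conditions: K2CO3, MeCN, rt
Reagents that add atoms: diethyl bromomalonate, CCOC(=O)C(Br)C(=O)OCC
Why: SN2 N-alkylation of the secondary amine by the activated α-bromomalonate installs C21 with two identical ester groups, so no stereocentre arises at this stage.

Step 8
Reactants: 15 tertiary aminomalonate; 16 formaldehyde (as paraformaldehyde)
Product: 18 tricyclic keto diester (piperidine N4–C5–C6–C23–C22–C21 closed, C21 gem-diester, C23–H), via exocyclic enone 17 (not isolated)
Conditions: (CH2O)n, N-methylanilinium trifluoroacetate, THF, 65 °C; then DBU, rt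
Reagents that add atoms: formaldehyde, C=O
Why: Mannich-type α-methylenation of the only enolisable ketone α-carbon (C23) gives the exocyclic enone, and DBU should trigger the 6-endo-trig intramolecular Michael addition of the malonate carbon C21 to the new CH2 (C22); aminomethylation at C21 is reversible and unproductive, and the C23–H centre is erased in step 9.

Step 9
Reactants: 18 tricyclic keto diester; 16 formaldehyde (monomer)
Product: 20 bridged δ-lactone (C26(=O)–O25–C24 spanning C21 and C23; C14 ketone; C20 ethyl ester), via aldol adduct 19 (not isolated)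
Conditions: LiHMDS, THF, −78 °C; CH2O (gas from cracked paraformaldehyde), −78 → 0 °C; AcOH
Reagents that add atoms: formaldehyde, C=O
Why: Aldol addition of the regiodefined C23 enolate to formaldehyde on the face syn to H6 (angular alkylation giving the cis-fused piperidine) creates quaternary C23, and the alkoxide can lactonise only with the ester cis to C24 (bicyclo[3.3.1] constraint), which differentiates the two esters and so fixes C21.

Step 10
Reactants: 20 bridged δ-lactone; 21 dibromomethane
Product: 22 diene lactone (C14=C15H2 conjugated with C12=C13)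
Conditions: Zn, CH2Br2, TiCl4, THF/CH2Cl2, 0 °C → rt
Reagents that add atoms: dibromomethane, BrCBr
Why: Takai–Lombardo methylenation is non-basic and selective for the hindered enone carbonyl over lactone and esters, and is placed here because no second ketone is yet present.

Step 11
Reactants: 22 diene lactone
Product: 24 O-TES pyrrolidinone β-keto ester (C2 bears Me and CO2allyl), via lithium alkoxide 23 (not isolated)
Conditions: LDA, THF, −78 → −30 °C; then Et3SiCl, −78 → 0 °C
Reagents that add atoms: chlorotriethylsilane, CC[Si](Cl)(CC)CC
Why: Intramolecular Claisen (Dieckmann-type) acylation: the allyl ester enolate at C2 should attack the bridging δ-lactone carbonyl C26 (5-exo-trig, more electrophilic than the ethyl ester), closing the pyrrolidin-3-one and releasing O25, which is silylated in situ; the C2 configuration is irrelevant here.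

Step 12
Reactants: 24 O-TES pyrrolidinone β-keto ester
Product: 25 O-TES 4-methylpyrrolidin-3-one ethyl ester (C2–H, both epimers)
Conditions: Pd(OAc)2 (5 mol %), PPh3, HCO2H, Et3N, THF, rt
Reagents that add atoms: none
Why: Palladium-catalysed deallylation–decarboxylation of the allyl β-keto ester with formate (Tsuji–Trost type) removes the activating ester under neutral conditions that the acid-sensitive diene should tolerate.

Step 13
Reactants: 25 O-TES 4-methylpyrrolidin-3-one ethyl ester
Product: 26 diol (C20H2–OH and C26H–OH, C26 both epimers)
Conditions: LiAlH4, THF, 0 °C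
Reagents that add atoms: none
Why: Hydride reduction of ester and ketone together avoids a chemoselective ester-to-aldehyde reduction beside a ketone; silyl ether, amine and diene are inert.

Step 14
Reactants: 26 diol
Product: 27 dienyl keto aldehyde (C20 aldehyde and C26 ketone on quaternary C21)
Conditions: Dess–Martin periodinane, pyridine, CH2Cl2, 0 °C → rt
Reagents that add atoms: none
Why: Dess–Martin oxidation of both alcohols under neutral conditions should give the non-enolisable β-keto aldehyde without retro-Claisen loss of the formyl group; it is used crude.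

Step 15
Reactants: 27 dienyl keto aldehyde; 28 ethyl bromoacetate
Product: 29 seco hydroxy ester (C15–C16 and C14–C20 formed; ethyl propanoate arm on C14; C20–OH, both epimers)
Conditions: 28 (2 equiv), CrCl2 (10 mol %), 4CzIPN (2 mol %), Hantzsch ester (1.5 equiv), K2HPO4, DMF, blue LEDs, 25 °C
Reagents that add atoms: ethyl bromoacetate, BrCC(=O)OCC
Why: Cr(II), kept at a low stationary concentration by photoreduction, abstracts bromine from 28, the electrophilic radical •CH2CO2Et adds to the unsubstituted diene terminus C15, Cr(II) captures the resulting C12–C13–C14 allyl radical, and the allylchromium(III) adds through its substituted terminus C14 to the aldehyde C20. The closest known reaction type is the chromium-mediated three-component coupling of alkyl halides, 1,3-dienes and aldehydes (Nozaki–Hiyama–Kishi-type radical–polar crossover) in its dual photoredox/chromium form. The carbocycle C14–C20–C21–C22–C23 closes by intramolecular 5-exo carbonyl allylation through a bicyclic, boat-like chelated transition state, which creates the 2-azabicyclo[3.2.1]octane core and leaves the propanoate arm exo, ready for the 6-exo-trig lactonisation of step 16. C14 is substrate-controlled, since only the diene face syn to the 1,3-diaxial formyl group can bond (C13 ends endo, C15 exo), whereas C20 is not relied on: chelation is expected to place O19 syn to C13, and both C20 epimers converge in step 16. The step needs radical addition to the diene to outrun reduction of •CH2CO2Et to a chromium enolate (catalytic Cr, unhindered CH2 terminus), attack at C14 instead of C12 (five- versus seven-membered ring) and aldehyde-over-ketone selectivity (intrinsic to allylchromium reagents).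

Step 16
Reactants: 29 seco hydroxy ester
Product: 31 target lactone, via O-TES lactone 30 (not isolated)
Conditions: Cs2CO3, MeCN, 40 °C; then 1 M HCl, THF, 25 °C
Reagents that add atoms: none
Why: Base-mediated retro-aldol/aldol equilibration of the β-hydroxy ketone (the C20–C21 bond is aligned with the C26=O π system) should epimerise C20, only the epimer with O19 cis to the propanoate arm can lactonise (6-exo-trig) and so drains the equilibrium, C2 equilibrates to the assumed more stable configuration, and aqueous acid then removes the TES group.

Compound list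
1 | cycloheptanone | O=C1CCCCCC1 | starting material
2 | cyclohepta-2,6-dien-1-one | O=C1C=CCCC=C1 | intermediate
3 | potassium vinyltrifluoroborate | C=C[B-](F)(F)F.[K+] | starting material
4 | (S)-6-ethenylcyclohept-2-en-1-one | C=C[C@H]1CCC=CC(=O)C1 | intermediate
5 | [2-(1,3-dioxan-2-yl)ethyl]magnesium bromide | Br[Mg]CCC1OCCCO1 | starting material
6 | (3S,6S)-3-[2-(1,3-dioxan-2-yl)ethyl]-6-ethenylcycloheptan-1-one | C=C[C@H]1CC[C@@H](CCC2OCCCO2)CC(=O)C1 | intermediate
7 | keto aldehyde, 3-(5-ethenyl-3-oxocycloheptyl)propanal (configuration as in 6) | C=C[C@H]1CC[C@@H](CCC=O)CC(=O)C1 | intermediate (not isolated)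
8 | (6S,8aS)-6-ethenyl-1,2,6,7,8,8a-hexahydroazulen-4(5H)-one | C=C[C@H]1CC[C@H]2CCC=C2C(=O)C1 | intermediate
9 | 3-amino-2-methylpropanoic acid (racemic) | CC(CN)C(=O)O | starting material
10 | allyl alcohol | C=CCO | starting material
11 | allyl 3-amino-2-methylpropanoate (racemic) | CC(CN)C(=O)OCC=C | intermediate
12 | C5 aldehyde, 4-oxo-1,2,4,5,6,7,8,8a-octahydroazulene-6-carbaldehyde (ring centres as in 8) | O=C[C@H]1CC[C@H]2CCC=C2C(=O)C1 | intermediate (not isolated)
13 | secondary amine, allyl 2-methyl-3-{[(4-oxo-octahydroazulen-6-yl)methyl]amino}propanoate (C2 epimers) | C=CCOC(=O)C(C)CNC[C@H]1CC[C@H]2CCC=C2C(=O)C1 | intermediate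
14 | diethyl bromomalonate | CCOC(=O)C(Br)C(=O)OCC | starting material
15 | tertiary aminomalonate (N4 bears C5, C3 chain and CH(CO2Et)2) | C=CCOC(=O)C(C)CN(C[C@H]1CC[C@H]2CCC=C2C(=O)C1)C(C(=O)OCC)C(=O)OCC | intermediate
16 | formaldehyde (paraformaldehyde or monomer) | C=O | starting material
17 | exocyclic enone (C23=C22H2 derivative of 15) | C=CCOC(=O)C(C)CN(C[C@H]1CC[C@H]2CCC=C2C(=O)C1=C)C(C(=O)OCC)C(=O)OCC | intermediate (not isolated)
18 | tricyclic keto diester (piperidine closed, C21 gem-diester, C23–H both epimers) | C=CCOC(=O)C(C)CN1C[C@H]2CC[C@H]3CCC=C3C(=O)C2CC1(C(=O)OCC)C(=O)OCC | intermediate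
19 | aldol adduct (C23 quaternary with C24H2OH) | C=CCOC(=O)C(C)CN1C[C@H]2CC[C@H]3CCC=C3C(=O)[C@@]2(CO)CC1(C(=O)OCC)C(=O)OCC | intermediate (not isolated)
20 | bridged δ-lactone (C26(=O)–O25–C24 across C21/C23, C14 ketone, C20 ethyl ester) | C=CCOC(=O)C(C)CN1C[C@H]2CC[C@H]3CCC=C3C(=O)[C@]24COC(=O)[C@]1(C4)C(=O)OCC | intermediate
21 | dibromomethane | BrCBr | starting material
22 | diene lactone (C14=C15H2) | C=CCOC(=O)C(C)CN1C[C@H]2CC[C@H]3CCC=C3C(=C)[C@]24COC(=O)[C@]1(C4)C(=O)OCC | intermediate
23 | hydroxy pyrrolidinone β-keto ester (formed as lithium alkoxide at O25) | C=CCOC(=O)C1(C)CN2C[C@H]3CC[C@H]4CCC=C4C(=C)[C@@]3(CO)C[C@]2(C(=O)OCC)C1=O | intermediate (not isolated)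
24 | O-TES pyrrolidinone β-keto ester | C=CCOC(=O)C1(C)CN2C[C@H]3CC[C@H]4CCC=C4C(=C)[C@@]3(CO[Si](CC)(CC)CC)C[C@]2(C(=O)OCC)C1=O | intermediate
25 | O-TES 4-methylpyrrolidin-3-one ethyl ester (C2 epimers) | CC1CN2C[C@H]3CC[C@H]4CCC=C4C(=C)[C@@]3(CO[Si](CC)(CC)CC)C[C@]2(C(=O)OCC)C1=O | intermediate
26 | diol (C20H2OH, C26H–OH) | CC1CN2C[C@H]3CC[C@H]4CCC=C4C(=C)[C@@]3(CO[Si](CC)(CC)CC)C[C@]2(CO)C1O | intermediate
27 | dienyl keto aldehyde | CC1CN2C[C@H]3CC[C@H]4CCC=C4C(=C)[C@@]3(CO[Si](CC)(CC)CC)C[C@]2(C=O)C1=O | intermediate
28 | ethyl bromoacetate | BrCC(=O)OCC | starting material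
29 | seco hydroxy ester (C20 and C2 epimers) | CC1CN2C[C@H]3CC[C@H]4CCC=C4[C@@]5(CCC(=O)OCC)C(O)[C@@]2(C[C@@]35CO[Si](CC)(CC)CC)C1=O | intermediate
30 | O-TES lactone (triethylsilyl ether of the target) | C[C@@H]1CN2C[C@H]3CC[C@H]4CCC=C4[C@@]45CCC(=O)O[C@@H]4[C@@]2(C[C@@]35CO[Si](CC)(CC)CC)C1=O | intermediate (not isolated)
31 | target hexacyclic hydroxy lactone | C[C@@H]1CN2C[C@H]3CC[C@H]4CCC=C4[C@@]45CCC(=O)O[C@@H]4[C@@]2(C[C@@]35CO)C1=O | target

Total step count: 16. Longest linear sequence: 15 steps (steps 1–4 and 6–16; step 5 is a one-step side branch).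

Steps most likely to fail

Step 15. The acetate radical may be reduced to a chromium enolate or quenched by hydrogen-atom transfer before it adds to the diene, and capture of the allyl radical may be incomplete. The fallback sets out from 27 and separates the two bond formations into classical reactions. Copper-photoredox atom-transfer radical addition of 28 to the diene ([Cu(dap)2]Cl, green LEDs, MeCN) should give the allylic bromide F1 (1,4-adduct, Br on C12, C13=C14 tetrasubstituted). Stoichiometric CrCl2 (THF/DMF, rt) then effects the intramolecular Nozaki–Hiyama–Kishi allylation and returns to 29.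

Step 16. The retro-aldol/aldol equilibration may stall, or the ring-opened keto aldehyde may be diverted before it recloses. The fallback sets out from 29 and epimerises the hindered carbinol by reversible hydrogen transfer instead of C–C cleavage, with a ruthenium alcohol-racemisation catalyst [(η5-C5Ph5)Ru(CO)2Cl, t-BuOK, toluene, 70 °C]. The C26 ketone takes part in the same redox equilibrium, and all species are drained by lactonisation of the cis epimer to 30. Acid treatment as before returns to 31. No new isolable compound arises (no new compound, F0).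

Step 11. The allyl ester enolate may undergo [3,3] rearrangement or O-silylation before it acylates, or it may attack the ethyl ester. The fallback sets out from 22: the allyl ester is first cleaved (Pd(PPh3)4, morpholine, THF) to the amino acid F2. Its dianion (LDA, 2.2 equiv, THF, 0 °C) should acylate on the lactone carbonyl, and the β-keto acid loses CO2 on mild acidic work-up to give the hydroxy ketone F3. Silylation (Et3SiCl, imidazole, CH2Cl2) returns to 25.

Further compounds
F1 | step 15 | allylic bromide (1,4-adduct of ethyl bromoacetate to the diene of 27) | CC1CN2C[C@H]3CC[C@H]4CCC(Br)C4=C(CCC(=O)OCC)[C@@]3(CO[Si](CC)(CC)CC)C[C@]2(C=O)C1=O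
F2 | step 11 | amino acid (free C2 carboxylic acid of diene lactone 22) | OC(=O)C(C)CN1C[C@H]2CC[C@H]3CCC=C3C(=C)[C@]24COC(=O)[C@]1(C4)C(=O)OCC
F3 | step 11 | hydroxy ketone (desilyl 25) | CC1CN2C[C@H]3CC[C@H]4CCC=C4C(=C)[C@@]3(CO)C[C@]2(C(=O)OCC)C1=O
F0 | step 16 | none | none
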